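All runs were generated by integration from invented constants; scatter was added.

Compared at 4.00 h, the north, west and east runs hold about the same D, 54.0%, 54.5% and 54.3%, but different L, 20.5%, 27.8% and 29.3%.

| flask | D | X | remark | time |
|---|---|---|---|---|
| north | 0.065 M | 0.026 M | run made earlier |  |
| west | 0.065 M | 0.10 M | run made earlier |  |
| east | 0.033 M | 0.052 M | run made earlier |  |
| flask | 0.065 M | 0.0520 M |  | 6.0 h |

| run | time / h | L / % | D / % |
|---|---|---|---|
| north | 0.500 | 2.9 | 92.5 |
| north | 1.00 | 7.3 | 85.9 |
| north | 1.50 | 11.8 | 79.4 |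
| north | 2.00 | 14.0 | 72.8 |
| north | 2.50 | 16.6 | 67.4 |
| north | 3.00 | 18.3 | 62.8 |
| north | 4.00 | 20.5 | 54.0 |
| west | 0.200 | 2.5 | 96.8 |
| west | 0.500 | 5.4 | 93.0 |
| west | 1.00 | 10.1 | 86.2 |
| west | 1.50 | 14.4 | 79.4 |
| west | 2.00 | 17.9 | 73.3 |
| west | 3.00 | 24.3 | 63.0 |
| west | 4.00 | 27.8 | 54.5 |
| east | 0.333 | 2.4 | 95.4 |
| east | 0.833 | 7.9 | 87.8 |
| east | 1.50 | 14.0 | 79.2 |
| east | 2.50 | 20.7 | 67.9 |
| east | 4.00 | 29.3 | 54.3 |

(readings scatter by 0.5 percentage points)

- the numbers in the tables scatter with a standard deviation of 0.5 percentage points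

1. amount of L in percent of the D charged, at 20 min, 1.5 h and 6.0 h

So work with the fraction of D left, not with the L made. The north reading gives k = ln(charged/left)/t = 0.154 h⁻¹, and exp(-kt) then leaves 39.7% of D in the new flask at 6.0 h.

A bench rule of thumb says that L is a fixed share of the D lost. This capture share, L formed per D lost (the selectivity), reads 0.673 in the east run at 1.5 h. East has the X charge of the new flask, so you take its readings for the early points: 2.4% at 20 min and 14.0% at 1.5 h. Carried on, the rule gives 40.6% at 6.0 h.

The border shows in the ratio of X to D charged, 0.400 in north and 0.800 in the new flask, which is twice as much. At 1.5 h the north share is already down to 0.573, lower than east's, with L then equal to 0.295 of the X charge. From there to 4.00 h, the north readings give a share of 0.343 for the further D lost. Take the north reading of 0.295 as the border. On this reckoning the new flask comes to it at 23.6% of L, below the rule's end value. Counting the remaining D lost at the lower share, you commit to 32.3% at 6.0 h.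

The forecast gives 2.3%, 13.6% and 35%, "Stepping forward with falling X gives roughly 35 % at 6 h", which at 6.0 h is higher than your value.

    D → E (k = 0.00257 min⁻¹)
    X + E ⇌ J (K = 110 M⁻¹, k = 0.0685 M⁻¹ min⁻¹)
    X + E → L (k = 2.65 M⁻¹ min⁻¹)
    X + L → Z (k = 0.0462 M⁻¹ min⁻¹)
    E → Q (k = 0.00986 min⁻¹)
    2 X → G (k = 0.185 M⁻¹ min⁻¹)

The new flask gives 2.74%, 13.7% and 27.9%, so your end value stands 4.4 points high. In the new flask, half of the turnover up to 6.0 h of the turning of 2 X into G is done by 0.389 h, much earlier than the same half of the turning of D into E, at 2.33 h. At 6.00 h the new flask holds X, the limiting reagent, at 0.551% of its own charge, and its capture share up to then is 0.462, lower than the 0.673 read in the east run at 1.5 h.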